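## Retrosynthetic overview

1. The target is a (2R,3S)-flavan-3-ol (ring A = phloroglucinol ring; ring C = pyran with O1, C2, C3, C4; ring B on C2) whose C8 and O7 carry a spiro-linked 4,6-dihydroxybenzofuran-3-one (furanone ring E, benzo ring F) through dihydrofuran ring D; Cs is the spiro carbon and Cb the benzylic carbon of ring D, which bears ring G.
2. Late disconnections: O7–Cb (ring D, debenzylative cyclisation), the aryl–O bond of ring E (SNAr of a tertiary alkoxide on a fluoroarene) and C8–Cs (aryl-metal addition to a chiral 1,2-diketone); before these the C4 ketone, present only to build ring C, is removed.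
3. Key disconnection: ring C is opened at O1–C8a, C2–C3 and C4–C4a into 3,5-bis(benzyloxy)benzyne, 4-(benzyloxy)benzaldehyde and a glycolate ester enolate, which are joined in one operation.
4. Enabling feature: ring A is a phloroglucinol in which C8a (bearing O1) and C4a (bearing C4) are neighbours and the C5 oxygen sits on the carbon beside C4a, so a C4a≡C8a aryne takes up O1 at C8a and the acyl carbon C4 at C4a; the C2–C3–C4 unit is at the same time an aldol whose aldehyde oxygen becomes O1.
5. Ring order: C (step 4), then E (step 15), then D (step 16); rings B and G both come from the same benzaldehyde, rings A and F from 3,5-bis(benzyloxy)phenol and 1,3,5-trifluorobenzene.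

Key step: step 4

Assumption: the (R,R)-ProPhenol ligand is taken to give the (S)-propargylic carbinol and the (S,S)-TsDPEN ruthenium catalyst to be matched with the (2R,3R)-flavanone (quadrant model plus axial hydride delivery); if either sense is the opposite in practice, the enantiomeric ligand or catalyst is used with no other change.

## Route

Step 1
Reactants: 1 3,5-bis(benzyloxy)phenol
Product: 2 3,5-bis(benzyloxy)phenyl N-(propan-2-yl)carbamate
Conditions: i-PrNCO, Et3N (cat.), CH2Cl2, 23 °C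
Reagents that add atoms: isopropyl isocyanate, CC(C)N=C=O
Why: Addition of the phenol to the isocyanate installs a cleavable carbamate that will direct ortho-metalation.

Step 2
Reactants: 2 3,5-bis(benzyloxy)phenyl N-(propan-2-yl)carbamate
Product: 5 3,5-bis(benzyloxy)-2-(trimethylsilyl)phenyl N-(propan-2-yl)carbamate, via N-silyl carbamate 3 (not isolated), via C-silylated N-silyl carbamate 4 (not isolated)
Conditions: TMEDA, t-BuMe2SiOTf, Et2O, 0 → 23 °C; TMEDA, n-BuLi, −78 °C; Me3SiCl, −78 → 23 °C; aq. NaHSO4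
Reagents that add atoms: chlorotrimethylsilane, C[Si](C)(C)Cl
Why: Directed ortho-metalation: transient N-silylation masks the N–H, the carbamate directs lithiation to the position between itself and a benzyloxy group (the two such positions are equivalent), Me3SiCl traps the aryllithium and the N-silyl group is lost on acidic work-up.

Step 3
Reactants: 5 3,5-bis(benzyloxy)-2-(trimethylsilyl)phenyl N-(propan-2-yl)carbamate
Product: 7 3,5-bis(benzyloxy)-2-(trimethylsilyl)phenyl trifluoromethanesulfonate, via silyl phenol 6 (not isolated)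
Conditions: Et2NH, DBU, MeCN, 40 °C; then PhNTf2, 23 °C
Reagents that add atoms: N-phenylbis(trifluoromethanesulfonimide), O=S(=O)(N(c1ccccc1)S(=O)(=O)C(F)(F)F)C(F)(F)F
Why: Base-induced loss of isopropyl isocyanate (trapped by Et2NH as a urea) frees the phenoxide, which is triflated in the same flask to give the ortho-silyl aryl triflate aryne precursor.

Step 4
Reactants: 8 methyl 2-(benzyloxy)acetate; 9 4-(benzyloxy)benzaldehyde; 7 3,5-bis(benzyloxy)-2-(trimethylsilyl)phenyl trifluoromethanesulfonate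
Product: 13 rac-(2R,3R)-3,5,7-tris(benzyloxy)-2-[4-(benzyloxy)phenyl]chroman-4-one, via lithium enolate 10 (not isolated), via lithium aldolate 11 (not isolated), via aryne 12 (not isolated)
Conditions: 8, LiN(SiMe3)2, THF, −78 °C; 9, −78 °C; then 7, CsF, 18-crown-6, −78 → 23 °C
Reagents that add atoms: none
Why: Proposed new method: enolate 10 adds to aldehyde 9 (C2–C3 bond), the aldolate oxygen of 11 then adds to aryne 12 released from 7 by fluoride (O1–C8a bond), and the resulting aryl anion at C4a attacks the methyl ester in a 6-exo-trig acyl substitution (C4–C4a bond) that closes ring C as the 4-ketone; the closest known reaction is the fluoride-mediated annulation of arynes with salicylate esters to xanthones (O-arylation followed by acyl capture by the aryl anion), here fed by an ester aldolate instead of a phenoxide. Regioselectivity is secured by the benzyloxy group beside the triple bond: the alkoxide attacks the aryne carbon remote from it, so the negative charge builds up on the carbon flanked by the σ-withdrawing C–O bond, which puts O1 on C8a and the acyl carbon on C4a and gives the 5,7-dioxygenation pattern. The aldol is complete at −78 °C before any aryne is released, which keeps free enolate and aldehyde away from the aryne. C2 and C3 are formed without absolute control, and C3, now α to the ketone, should equilibrate under the basic fluoride medium to the 2,3-trans isomer with both substituents equatorial, so 13 is expected as the racemic trans compound and the absolute configuration is set in step 5. The step needs O-attack of the aldolate to outrun retro-aldol and acyl capture to outrun proton transfer to the aryl anion; the crown-ether-assisted fluoride release at low temperature and the six-membered geometry of the acyl transfer are relied on for this.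

Step 5
Reactants: 13 rac-(2R,3R)-3,5,7-tris(benzyloxy)-2-[4-(benzyloxy)phenyl]chroman-4-one
Product: 14 (2R,3S,4R)-3,5,7-tris(benzyloxy)-2-[4-(benzyloxy)phenyl]chroman-4-ol
Conditions: RuCl[(S,S)-TsDPEN](p-cymene) (cat.), HCO2H/Et3N (5:2), EtOAc, 30 °C, stopped near half conversion
Reagents that add atoms: none
Why: Noyori–Ikariya asymmetric transfer hydrogenation with kinetic resolution, a reaction type known for racemic flavanones: for the (2R,3R)-ketone the face preferred by the (S,S)-catalyst is also the axial face preferred by the ring, so it should be reduced to the 2,4-cis alcohol while the (2S,3S)-ketone is left behind and separated, which fixes the absolute configuration of C2 and C3.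

Step 6
Reactants: 14 (2R,3S,4R)-3,5,7-tris(benzyloxy)-2-[4-(benzyloxy)phenyl]chroman-4-ol
Product: 15 (2R,3S)-3,5,7-tris(benzyloxy)-2-[4-(benzyloxy)phenyl]chromane
Conditions: Et3SiH, CF3CO2H, CH2Cl2, −20 → 0 °C
Reagents that add atoms: none
Why: Ionic hydrogenation: the C4 hydroxyl ionises to a cation stabilised by the 5,7-dioxygenated ring A and is reduced by the silane, which removes the temporary oxygen of the key step without touching C2 or C3.

Step 7
Reactants: 15 (2R,3S)-3,5,7-tris(benzyloxy)-2-[4-(benzyloxy)phenyl]chromane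
Product: 16 (2R,3S)-3,5,7-tris(benzyloxy)-2-[4-(benzyloxy)phenyl]-8-bromochromane
Conditions: NBS, CH2Cl2, −20 °C
Reagents that add atoms: N-bromosuccinimide, O=C1CCC(=O)N1Br
Why: Electrophilic aromatic bromination of ring A, which in 5,7-di-O-benzyl flavan-3-ols is known to go to C8 (C6 is flanked by two benzyloxy groups and ring B is far less activated).

Step 8
Reactants: 17 1,3,5-trifluorobenzene
Product: 18 1,3-bis(benzyloxy)-5-fluorobenzene
Conditions: BnOH, NaH, NMP, 0 → 80 °C
Reagents that add atoms: benzyl alcohol, OCc1ccccc1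
Why: Twofold SNAr by benzyl oxide; each alkoxy group introduced slows the next substitution, so the third fluoride should stay.

Step 9
Reactants: 18 1,3-bis(benzyloxy)-5-fluorobenzene
Product: 19 2,4-bis(benzyloxy)-6-fluorobenzaldehyde
Conditions: POCl3, DMF, 0 → 60 °C; aq. NaOAc
Reagents that add atoms: N,N-dimethylformamide, CN(C)C=O; water, O
Why: Vilsmeier–Haack formylation at the position ortho and para to the two benzyloxy groups that is flanked by fluorine, the less hindered of the two doubly activated positions.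

Step 10
Reactants: 19 2,4-bis(benzyloxy)-6-fluorobenzaldehyde
Product: 20 1,5-bis(benzyloxy)-2-ethynyl-3-fluorobenzene
Conditions: dimethyl (1-diazo-2-oxopropyl)phosphonate, K2CO3, MeOH/THF, 23 °C
Reagents that add atoms: dimethyl (1-diazo-2-oxopropyl)phosphonate, COP(=O)(OC)C(=[N+]=[N-])C(C)=O
Why: Seyferth–Gilbert homologation in the Ohira–Bestmann variant converts the aldehyde into the terminal alkyne with one added carbon.

Step 11
Reactants: 20 1,5-bis(benzyloxy)-2-ethynyl-3-fluorobenzene; 9 4-(benzyloxy)benzaldehyde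
Product: 21 (1S)-1-[4-(benzyloxy)phenyl]-3-[2,4-bis(benzyloxy)-6-fluorophenyl]prop-2-yn-1-ol
Conditions: Me2Zn, (R,R)-ProPhenol (cat.), Ph3PO (cat.), toluene, 0 °C
Reagents that add atoms: none
Why: Catalytic enantioselective addition of the alkynylzinc to an aromatic aldehyde (dinuclear zinc–ProPhenol catalysis) sets the carbinol carbon Cb by catalyst control; Cb later controls Cs.

Step 12
Reactants: 21 (1S)-1-[4-(benzyloxy)phenyl]-3-[2,4-bis(benzyloxy)-6-fluorophenyl]prop-2-yn-1-ol
Product: 22 1,5-bis(benzyloxy)-2-{(3S)-3-(benzyloxy)-3-[4-(benzyloxy)phenyl]prop-1-yn-1-yl}-3-fluorobenzene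
Conditions: BnBr, Ag2O, CH2Cl2, 23 °C, dark
Reagents that add atoms: benzyl bromide, BrCc1ccccc1
Why: Neutral silver-oxide benzylation avoids base-induced propargyl–allene isomerisation and breaks no bond to Cb, so its configuration is kept.

Step 13
Reactants: 22 1,5-bis(benzyloxy)-2-{(3S)-3-(benzyloxy)-3-[4-(benzyloxy)phenyl]prop-1-yn-1-yl}-3-fluorobenzene
Product: 23 (3S)-3-(benzyloxy)-1-[2,4-bis(benzyloxy)-6-fluorophenyl]-3-[4-(benzyloxy)phenyl]propane-1,2-dione
Conditions: KMnO4, NaHCO3, MgSO4, acetone/H2O, 0 → 23 °C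
Reagents that add atoms: potassium permanganate, [K+].[O-][Mn](=O)(=O)=O
Why: Buffered permanganate oxidation of an internal alkyne to the 1,2-diketone; cold, neutral conditions are chosen to spare the now enolisable Cb–H.

Step 14
Reactants: 16 (2R,3S)-3,5,7-tris(benzyloxy)-2-[4-(benzyloxy)phenyl]-8-bromochromane; 23 (3S)-3-(benzyloxy)-1-[2,4-bis(benzyloxy)-6-fluorophenyl]-3-[4-(benzyloxy)phenyl]propane-1,2-dione
Product: 26 (2S,3S)-3-(benzyloxy)-1-[2,4-bis(benzyloxy)-6-fluorophenyl]-3-[4-(benzyloxy)phenyl]-2-hydroxy-2-{(2R,3S)-3,5,7-tris(benzyloxy)-2-[4-(benzyloxy)phenyl]chroman-8-yl}propan-1-one, via aryllithium 24 (not isolated), via arylmagnesium bromide 25 (not isolated)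
Conditions: t-BuLi, THF, −78 °C; MgBr2·OEt2, −78 °C; 23, −78 → −40 °C; aq. NH4Cl
Reagents that add atoms: none
Why: Bromine–lithium exchange and transmetalation give a C8 Grignard reagent that should add to the ketone next to Cb (the other carbonyl is a twisted, doubly ortho-substituted, electron-rich aryl ketone), and magnesium held between that C=O and the Cb benzyloxy oxygen (Cram chelate model) exposes the face anti to ring G, which sets Cs as (S).

Step 15
Reactants: 26 (2S,3S)-3-(benzyloxy)-1-[2,4-bis(benzyloxy)-6-fluorophenyl]-3-[4-(benzyloxy)phenyl]-2-hydroxy-2-{(2R,3S)-3,5,7-tris(benzyloxy)-2-[4-(benzyloxy)phenyl]chroman-8-yl}propan-1-one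
Product: 27 (2S)-4,6-bis(benzyloxy)-2-{(S)-(benzyloxy)[4-(benzyloxy)phenyl]methyl}-2-{(2R,3S)-3,5,7-tris(benzyloxy)-2-[4-(benzyloxy)phenyl]chroman-8-yl}benzofuran-3(2H)-one
Conditions: Cs2CO3, DMF, 40 °C
Reagents that add atoms: none
Why: Intramolecular SNAr (5-exo) of the tertiary alkoxide on the fluoride ortho to the ketone closes ring E; no bond to Cs is broken, so its configuration is retained.

Step 16
Reactants: 27 (2S)-4,6-bis(benzyloxy)-2-{(S)-(benzyloxy)[4-(benzyloxy)phenyl]methyl}-2-{(2R,3S)-3,5,7-tris(benzyloxy)-2-[4-(benzyloxy)phenyl]chroman-8-yl}benzofuran-3(2H)-one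
Product: 28 (2S,2′R,3′S,8′S)-3′,4,5′,6-tetrakis(benzyloxy)-2′,8′-bis[4-(benzyloxy)phenyl]-3′,4′-dihydro-2′H,8′H-spiro[1-benzofuran-2,9′-furo[2,3-h]chromen]-3-one
Conditions: Me3SiOTf (cat.), CH2Cl2, −40 → 0 °C
Reagents that add atoms: none
Why: Debenzylative cycloetherification: ionisation of the Cb benzyl ether gives a cation stabilised by ring G, the neighbouring 7-benzyloxy oxygen closes ring D (5-exo) and passes its benzyl group to the released benzyl silyl ether, and because the closure is reversible under the acid Cb should settle with ring G cis to the ring-E oxygen and trans to the bulkier carbonyl, which is the (S) configuration (net retention).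

Step 17
Reactants: 28 (2S,2′R,3′S,8′S)-3′,4,5′,6-tetrakis(benzyloxy)-2′,8′-bis[4-(benzyloxy)phenyl]-3′,4′-dihydro-2′H,8′H-spiro[1-benzofuran-2,9′-furo[2,3-h]chromen]-3-one
Product: 29 (2S,2′R,3′S,8′S)-3′,4,5′,6-tetrahydroxy-2′,8′-bis(4-hydroxyphenyl)-3′,4′-dihydro-2′H,8′H-spiro[1-benzofuran-2,9′-furo[2,3-h]chromen]-3-one
Conditions: H2 (1 atm), Pd(OH)2/C, THF/MeOH, 23 °C
Reagents that add atoms: none
Why: Hydrogenolysis of the six benzyl ethers under neutral conditions should leave the ketone, the benzylic C2–O1 and Cb–O7 ring bonds and the acid-sensitive spiro centre intact if stopped at full debenzylation.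

## Compound list

1 | 3,5-bis(benzyloxy)phenol | Oc1cc(OCc2ccccc2)cc(OCc2ccccc2)c1 | starting material
2 | 3,5-bis(benzyloxy)phenyl N-(propan-2-yl)carbamate | CC(C)NC(=O)Oc1cc(OCc2ccccc2)cc(OCc2ccccc2)c1 | intermediate
3 | 3,5-bis(benzyloxy)phenyl N-(tert-butyldimethylsilyl)-N-(propan-2-yl)carbamate (not isolated) | CC(C)N([Si](C)(C)C(C)(C)C)C(=O)Oc1cc(OCc2ccccc2)cc(OCc2ccccc2)c1 | intermediate
4 | 3,5-bis(benzyloxy)-2-(trimethylsilyl)phenyl N-(tert-butyldimethylsilyl)-N-(propan-2-yl)carbamate (not isolated) | CC(C)N([Si](C)(C)C(C)(C)C)C(=O)Oc1cc(OCc2ccccc2)cc(OCc2ccccc2)c1[Si](C)(C)C | intermediate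
5 | 3,5-bis(benzyloxy)-2-(trimethylsilyl)phenyl N-(propan-2-yl)carbamate | CC(C)NC(=O)Oc1cc(OCc2ccccc2)cc(OCc2ccccc2)c1[Si](C)(C)C | intermediate
6 | 3,5-bis(benzyloxy)-2-(trimethylsilyl)phenol (not isolated) | Oc1cc(OCc2ccccc2)cc(OCc2ccccc2)c1[Si](C)(C)C | intermediate
7 | 3,5-bis(benzyloxy)-2-(trimethylsilyl)phenyl trifluoromethanesulfonate | FC(F)(F)S(=O)(=O)Oc1cc(OCc2ccccc2)cc(OCc2ccccc2)c1[Si](C)(C)C | intermediate
8 | methyl 2-(benzyloxy)acetate | COC(=O)COCc1ccccc1 | starting material
9 | 4-(benzyloxy)benzaldehyde | O=Cc1ccc(OCc2ccccc2)cc1 | starting material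
10 | lithium 2-(benzyloxy)-1-methoxyethen-1-olate, enolate of 8 (not isolated; geometry not defined) | [Li+].[O-]C(OC)=COCc1ccccc1 | intermediate
11 | lithium salt of methyl 2-(benzyloxy)-3-[4-(benzyloxy)phenyl]-3-hydroxypropanoate (not isolated; racemic mixture of diastereomers) | [Li+].[O-]C(c1ccc(OCc2ccccc2)cc1)C(OCc1ccccc1)C(=O)OC | intermediate
12 | 3,5-bis(benzyloxy)benzyne, 1,2-didehydro-3,5-bis(benzyloxy)benzene (not isolated) | C1#CC(OCc2ccccc2)=CC(OCc2ccccc2)=C1 | intermediate
13 | rac-(2R,3R)-3,5,7-tris(benzyloxy)-2-[4-(benzyloxy)phenyl]chroman-4-one (racemic 2,3-trans; the 2R,3R enantiomer is drawn) | O=C1c2c(OCc3ccccc3)cc(OCc3ccccc3)cc2O[C@H](c2ccc(OCc3ccccc3)cc2)[C@H]1OCc1ccccc1 | intermediate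
14 | (2R,3S,4R)-3,5,7-tris(benzyloxy)-2-[4-(benzyloxy)phenyl]chroman-4-ol | O[C@@H]1c2c(OCc3ccccc3)cc(OCc3ccccc3)cc2O[C@H](c2ccc(OCc3ccccc3)cc2)[C@H]1OCc1ccccc1 | intermediate
15 | (2R,3S)-3,5,7-tris(benzyloxy)-2-[4-(benzyloxy)phenyl]chromane (tetra-O-benzyl-(+)-afzelechin) | O(Cc1ccccc1)c1cc(OCc2ccccc2)c2c(c1)O[C@H](c1ccc(OCc3ccccc3)cc1)[C@@H](OCc1ccccc1)C2 | intermediate
16 | (2R,3S)-3,5,7-tris(benzyloxy)-2-[4-(benzyloxy)phenyl]-8-bromochromane | O(Cc1ccccc1)c1cc(OCc2ccccc2)c2c(c1Br)O[C@H](c1ccc(OCc3ccccc3)cc1)[C@@H](OCc1ccccc1)C2 | intermediate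
17 | 1,3,5-trifluorobenzene | Fc1cc(F)cc(F)c1 | starting material
18 | 1,3-bis(benzyloxy)-5-fluorobenzene | Fc1cc(OCc2ccccc2)cc(OCc2ccccc2)c1 | intermediate
19 | 2,4-bis(benzyloxy)-6-fluorobenzaldehyde | O=Cc1c(F)cc(OCc2ccccc2)cc1OCc1ccccc1 | intermediate
20 | 1,5-bis(benzyloxy)-2-ethynyl-3-fluorobenzene | C#Cc1c(F)cc(OCc2ccccc2)cc1OCc1ccccc1 | intermediate
21 | (1S)-1-[4-(benzyloxy)phenyl]-3-[2,4-bis(benzyloxy)-6-fluorophenyl]prop-2-yn-1-ol | O[C@H](C#Cc1c(F)cc(OCc2ccccc2)cc1OCc1ccccc1)c1ccc(OCc2ccccc2)cc1 | intermediate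
22 | 1,5-bis(benzyloxy)-2-{(3S)-3-(benzyloxy)-3-[4-(benzyloxy)phenyl]prop-1-yn-1-yl}-3-fluorobenzene | C(c1ccccc1)O[C@H](C#Cc1c(F)cc(OCc2ccccc2)cc1OCc1ccccc1)c1ccc(OCc2ccccc2)cc1 | intermediate
23 | (3S)-3-(benzyloxy)-1-[2,4-bis(benzyloxy)-6-fluorophenyl]-3-[4-(benzyloxy)phenyl]propane-1,2-dione | O=C(c1c(F)cc(OCc2ccccc2)cc1OCc1ccccc1)C(=O)[C@@H](OCc1ccccc1)c1ccc(OCc2ccccc2)cc1 | intermediate
24 | 8-lithio derivative of 15, {(2R,3S)-3,5,7-tris(benzyloxy)-2-[4-(benzyloxy)phenyl]chroman-8-yl}lithium (not isolated) | O(Cc1ccccc1)c1cc(OCc2ccccc2)c2c(c1[Li])O[C@H](c1ccc(OCc3ccccc3)cc1)[C@@H](OCc1ccccc1)C2 | intermediate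
25 | {(2R,3S)-3,5,7-tris(benzyloxy)-2-[4-(benzyloxy)phenyl]chroman-8-yl}magnesium bromide (not isolated) | O(Cc1ccccc1)c1cc(OCc2ccccc2)c2c(c1[Mg]Br)O[C@H](c1ccc(OCc3ccccc3)cc1)[C@@H](OCc1ccccc1)C2 | intermediate
26 | (2S,3S)-3-(benzyloxy)-1-[2,4-bis(benzyloxy)-6-fluorophenyl]-3-[4-(benzyloxy)phenyl]-2-hydroxy-2-{(2R,3S)-3,5,7-tris(benzyloxy)-2-[4-(benzyloxy)phenyl]chroman-8-yl}propan-1-one | O(Cc1ccccc1)c1cc(OCc2ccccc2)c2c(c1[C@@](O)(C(=O)c1c(F)cc(OCc3ccccc3)cc1OCc1ccccc1)[C@@H](OCc1ccccc1)c1ccc(OCc3ccccc3)cc1)O[C@H](c1ccc(OCc3ccccc3)cc1)[C@@H](OCc1ccccc1)C2 | intermediate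
27 | (2S)-4,6-bis(benzyloxy)-2-{(S)-(benzyloxy)[4-(benzyloxy)phenyl]methyl}-2-{(2R,3S)-3,5,7-tris(benzyloxy)-2-[4-(benzyloxy)phenyl]chroman-8-yl}benzofuran-3(2H)-one | O=C1c2c(OCc3ccccc3)cc(OCc3ccccc3)cc2O[C@]1([C@@H](OCc2ccccc2)c2ccc(OCc3ccccc3)cc2)c1c(OCc2ccccc2)cc(OCc2ccccc2)c2c1O[C@H](c1ccc(OCc3ccccc3)cc1)[C@@H](OCc1ccccc1)C2 | intermediate
28 | (2S,2′R,3′S,8′S)-3′,4,5′,6-tetrakis(benzyloxy)-2′,8′-bis[4-(benzyloxy)phenyl]-3′,4′-dihydro-2′H,8′H-spiro[1-benzofuran-2,9′-furo[2,3-h]chromen]-3-one (hexa-O-benzyl ether of 29) | O=C1c2c(OCc3ccccc3)cc(OCc3ccccc3)cc2O[C@]12c1c(cc(OCc3ccccc3)c3c1O[C@H](c1ccc(OCc4ccccc4)cc1)[C@@H](OCc1ccccc1)C3)O[C@H]2c1ccc(OCc2ccccc2)cc1 | intermediate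
29 | (2S,2′R,3′S,8′S)-3′,4,5′,6-tetrahydroxy-2′,8′-bis(4-hydroxyphenyl)-3′,4′-dihydro-2′H,8′H-spiro[1-benzofuran-2,9′-furo[2,3-h]chromen]-3-one | O=C1c2c(O)cc(O)cc2O[C@]12c1c(cc(O)c3c1O[C@H](c1ccc(O)cc1)[C@@H](O)C3)O[C@H]2c1ccc(O)cc1 | target

## Step count and risks

Total step count: 17. Longest linear sequence: 11 steps (steps 1–7 and 14–17); the diketone branch (steps 8–13) joins at step 14.

Steps most likely to fail:

1. Step 4 (Proposed new method). What may go wrong: proton transfer from the acidic C3–H to the aryl anion before it reaches the ester (giving an open O-aryl aldol), retro-aldol of the aldolate followed by C-arylation of the freed enolate, or capture of the aryne by the methoxide that is released. Fallback with known chemistry, setting out from 9: the known ketone 1-[2,4-bis(benzyloxy)-6-hydroxyphenyl]ethanone F1 is protected (MOMCl, i-Pr2NEt) as its methoxymethyl ether F2 and condensed with 9 (KOH, EtOH, Claisen–Schmidt) to chalcone F3. Juliá–Colonna epoxidation (poly-L-leucine, urea–H2O2, DBU, THF) should give the (2R,3S)-epoxide F4. HCl in MeOH removes the MOM group and the freed phenol opens the epoxide at the benzylic carbon with inversion to give the trans-dihydroflavonol F5. Benzylation of the 3-hydroxyl (BnBr, Ag2O) returns to the route at 13, now as the single (2R,3R) enantiomer, so that step 5 is run to full conversion without resolution.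

2. Step 14. What may go wrong: deprotonation of the diketone at Cb by the basic aryl-metal (loss of the Cb configuration and no addition), slow addition of the doubly ortho-substituted aryl nucleophile to the hindered ketone, or poor facial selectivity if magnesium bridges the two carbonyl oxygens instead of the carbonyl and the benzyloxy oxygen. Fallback, setting out from 15 (without bromination) and 23: a non-basic Friedel–Crafts hydroxyalkylation of ring A at C8 with SnCl4 in CH2Cl2 at −78 °C, in which the Lewis acid activates the ketone through the same five-membered chelate with the Cb benzyloxy oxygen; it comes back to the route at 26 and makes no new compound (F0).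

3. Step 16. What may go wrong: ionisation of the spiro C–O bond by the Lewis acid with irreversible aromatisation of ring D to a benzofuran, a 1,2-aryl shift in the Cb cation, capture of the cation by the pyran oxygen O1, or poor facial selectivity in the ring closure. Fallback, setting out from 27: hydrogenolysis (H2, Pd(OH)2/C, EtOAc/MeOH) of all eight benzyl groups gives the polyphenolic carbinol (2S)-4,6-dihydroxy-2-[(S)-hydroxy(4-hydroxyphenyl)methyl]-2-[(2R,3S)-3,5,7-trihydroxy-2-(4-hydroxyphenyl)chroman-8-yl]benzofuran-3(2H)-one F6. Warmed in aqueous MeOH near neutral pH, F6 should lose water through its 4-hydroxybenzyl alcohol (p-quinone methide) and close ring D by 5-exo attack of the 7-hydroxyl without any Lewis acid. It comes back to the route at 29, so step 17 falls away.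

## Further compounds

F1 | step 4 | 1-[2,4-bis(benzyloxy)-6-hydroxyphenyl]ethanone | CC(=O)c1c(O)cc(OCc2ccccc2)cc1OCc1ccccc1
F2 | step 4 | 1-[2,4-bis(benzyloxy)-6-(methoxymethoxy)phenyl]ethanone | CC(=O)c1c(OCOC)cc(OCc2ccccc2)cc1OCc1ccccc1
F3 | step 4 | (E)-1-[2,4-bis(benzyloxy)-6-(methoxymethoxy)phenyl]-3-[4-(benzyloxy)phenyl]prop-2-en-1-one | O=C(/C=C/c1ccc(OCc2ccccc2)cc1)c1c(OCOC)cc(OCc2ccccc2)cc1OCc1ccccc1
F4 | step 4 | [2,4-bis(benzyloxy)-6-(methoxymethoxy)phenyl]{(2R,3S)-3-[4-(benzyloxy)phenyl]oxiran-2-yl}methanone | O=C([C@@H]1O[C@H]1c1ccc(OCc2ccccc2)cc1)c1c(OCOC)cc(OCc2ccccc2)cc1OCc1ccccc1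
F5 | step 4 | (2R,3R)-5,7-bis(benzyloxy)-2-[4-(benzyloxy)phenyl]-3-hydroxychroman-4-one | O=C1c2c(OCc3ccccc3)cc(OCc3ccccc3)cc2O[C@H](c2ccc(OCc3ccccc3)cc2)[C@H]1O
F0 | step 14 | none | none
F6 | step 16 | (2S)-4,6-dihydroxy-2-[(S)-hydroxy(4-hydroxyphenyl)methyl]-2-[(2R,3S)-3,5,7-trihydroxy-2-(4-hydroxyphenyl)chroman-8-yl]benzofuran-3(2H)-one | O=C1c2c(O)cc(O)cc2O[C@]1([C@@H](O)c2ccc(O)cc2)c1c(O)cc(O)c2c1O[C@H](c1ccc(O)cc1)[C@@H](O)C2
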